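## Structural features

The target 15 is an isoflavone: benzene ring A is fused to a 4-pyranone ring C (O1, C2, C3, C4, C4a, C8a), and the 2,4,5-trimethoxyphenyl ring B is attached through the single bond C3–C1′. Ring A carries a free hydroxyl at C6 and a methoxyl at C7, with hydrogens at C5 and C8; ring B carries methoxyls at C2′, C4′ and C5′, and C2 carries a hydrogen. There is no stereocentre, so no stereocentres stand next to each other; the only one that appears in the route is a transient C3 centre in a chroman-4-one, which is erased when ring C is dehydrogenated. The fragile points are three:
- the C6 phenol, which is para to O1 and therefore an oxidation-prone hydroquinone monoether;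
- the C2=C3 bond, a vinylogous ester that is open to conjugate attack and to hydrogenation;
- the very electron-rich ring B, which is sensitive to electrophiles and one-electron oxidants.

The real difficulty is regiochemical: O6 (free) must be kept apart from O7 (methylated), and the C3–C4–C4a ketone must be assembled between two electron-rich arenes without disturbing that pattern. The key step uses the fact that C4 is a lone carbonyl carbon flanked by C4a of ring A (ortho to the O1-bearing C8a) and by C3, which carries ring B and C2. C4 can therefore come from carbon monoxide, C4a from an aryl iodide carbon, and C3 from the boron-bearing carbon of a 1-arylvinyl boronate whose =CH2 terminus becomes C2. Atom mapping confirms the ring A pattern: iodination of 3 para to its methoxyl and ortho to its hydroxyl puts iodine at the future C4a, benzyloxy at the future C6 and methoxyl at the future C7.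

## Logic of the disconnections

15 to 14: the O6–CH2 bond of a benzyl ether is cut. The C6 hydroxyl is the one free phenol and the most oxidisable site, so it should stay masked through every oxidative, basic and palladium-mediated operation; the benzyl group is already present in 1 and costs no step. The gain is a fully etherified, robust intermediate. The forward step must debenzylate without touching the C2=C3 bond or the four aryl methyl ethers.

14 to 13: no skeletal bond is cut; the C2=C3 double bond is traced back to C2–H and C3–H. The carbonylative coupling delivers C2 as a =CH2 group, one oxidation level below the chromone, and ring closure onto it gives a chroman-4-one. The gain is that 13 is the direct product of a conjugate addition, and its C3 centre may be racemic. The forward step must remove two hydrogens without attacking ring B or the benzyl ether.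

13 to 12 to 11: the O1–C2 bond is cut (retro-oxa-Michael), which opens ring C to 12, and O1 is then given a silyl mask, which leads to 11. This removes the heterocycle and leaves two arenes linked by a three-carbon enone. The forward step must be a 6-endo-trig closure onto an unhindered terminal methylene, triggered when the phenoxide is unmasked, under conditions that spare the benzyl ether.

11 to 5, 9 and 10: both bonds to C4 are cut, C4a–C4 and C4–C3. C4 is a ketone carbon between an arene carbon and an alkene carbon, which is the retron of a three-component carbonylative cross-coupling: C4 becomes 10, C4a the iodine-bearing carbon of 5, and C3 the boron-bearing carbon of 9. This is the largest simplification of the route, since the molecule falls into two arene fragments of similar size and a one-carbon gas. The forward step demands that CO insertion precedes transmetalation, that no oxygen nucleophile competes for the aroyl complex (hence the mask on O1), and that the hindered boronate still transfers its vinyl group.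

5 to 4 to 3: the O–Si bond and then the C–I bond at the future C4a are cut. The iodine sits where the electronics of 3 send an electrophile, ortho to the hydroxyl and para to the methoxyl. The gain is a ring A precursor with no halogen and one free phenol. The forward step must mono-iodinate at that position and silylate in the same flask, so that 4 need not be isolated.

3 to 2 to 1: the aryl C–O bond of the future O1 is traced back, through 2, to the aryl–CHO bond of 1. Compound 1 is a bulk chemical in which O6 already carries benzyl and O7 methyl, so the O6/O7 differentiation is bought and never has to be achieved. The forward step needs oxygen insertion with aryl migration and not hydride migration.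

9 to 7 and 8: the C3–B bond is cut. A boronate on the α-carbon of a styrene is not available by ordinary anti-Markovnikov hydroboration, so it is derived from a vinyl electrophile and 8. The forward step must be mild enough that 9 does not couple with unreacted 7.

7 to 6: the enol O–S bond is cut, which leads to 6, a commercial ketone that already holds ring B with its three methoxyls, C3 and C2. Only the methyl group can enolise, so regiochemistry is not an issue. The forward step must make and handle an electron-rich, labile vinyl triflate under strictly basic conditions.

## Other disconnections considered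

Alternative 1: The cut runs through ring A itself, at C5–C6 and C4a–C8a, so that ring A is built from a furan and an alkyne while ring B and the C3–C4 ketone ride in the dienophile. In the forward direction the silyloxyfuran A1 and the ethynyl ketone A2 would undergo a Diels–Alder addition; the oxa-bridged adduct would open at its ketal-like bridgehead and aromatise to the deoxybenzoin A3, with O1 silylated and the C6 hydroxyl free.
- In its favour: both donors of A1 make its unsubstituted α-carbon the nucleophilic terminus, so it should bond to the alkyne CH and give the required pattern. The O6/O7 distinction arises from the mechanism with no protecting group, a point on which this plan is better than the chosen one. A3 is a deoxybenzoin, so ring C can be closed with a one-carbon unit at the formyl oxidation level and no dehydrogenation is needed, a second point on which it is better.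
- Against it: A1 is a moisture-sensitive silyl ketene acetal. A2 has a methylene between a ketone and an electron-rich arene and can isomerise to an allenyl ketone or suffer conjugate addition. A push–pull furan may react by a stepwise Michael path. The silyl group can migrate between the two phenol oxygens. The free C6 phenol of A3 may be alkylated or formylated during the one-carbon insertion, which could bring a protecting step back.
- Comparison: structurally it builds ring A, which the chosen plan buys ready-made in 1. Mechanistically it relies on pericyclic polarity where the chosen plan relies on the innate selectivity of an aromatic iodination; both are credible. In step count it is about equal or one step shorter, which is named here as an advantage, but the diene and dienophile are less precedented than any step of the chosen route.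

Alternative 2: The cuts are O1–C8a, C4–C4a and O1–C2, so that ring C forms in one operation from an aryne and a β-methoxyacrylic acid. In the forward direction fluoride would release the symmetrical aryne from the silylaryl triflate A4; the carboxylate of acid A5 would add, the aryl anion would attack the carbonyl, and fragmentation would give an ortho-acyl phenoxide (formal insertion into the C–O bond). That phenoxide would then displace methoxide at C2 by addition–elimination to give A6.
- In its favour: three bonds and ring C are made in one step at the correct oxidation level, which is better than the chosen plan's closure followed by dehydrogenation. The symmetry of the aryne removes any regiochemical question in the insertion, and no transition metal is needed.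
- Against it: the same symmetry erases the O6/O7 distinction. A6 must be debenzylated twice to the catechol A7, which must then be mono-methylated at O7. O7 is the more acidic oxygen, being para to the C4 carbonyl, so the selectivity is plausible, but O6-methylation and double methylation would compete. A4 needs about four steps and A5 about three. Arynes and carboxylic acids often stop at the aryl ester, and the enol ether of A5 can itself add to the aryne.
- Comparison: structurally the chosen plan keeps the O6/O7 pattern fixed from the first step, whereas this plan must recreate it at the end. Mechanistically the aryne cascade is the more elegant ring C construction. In step count it is clearly longer (about ten steps).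

Alternative 3: The cuts are in ring B, at C5′–C6′, C1′–C2′ and C2′–C3′; ring B is assembled on a preformed chromone. In the forward direction the alkenyl carbene complex A8 would take up the alkyne of A9 and then a carbonyl ligand to give a vinylketene, which would electrocyclise and tautomerise to the phenol A10. O-Methylation of the new C2′ hydroxyl and debenzylation would follow.
- In its favour: the benzannulation rule for terminal alkynes puts the substituted alkyne carbon next to the new phenol, which gives exactly the 2′,4′,5′-oxygen pattern. The chromone is at the right oxidation level from the start, so no dehydrogenation is needed, which is better than the chosen plan. The single new phenol can be methylated without selectivity problems. Using a carbonyl ligand as a one-carbon unit is conceptually the equal of the chosen plan's use of 10.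
- Against it: chromium is stoichiometric. A8 is an uncommon and probably labile α-alkoxyvinyl carbene complex. A9 is an electron-poor alkyne conjugated to a Michael-accepting chromone, a substrate class prone to side paths in this reaction. The arene is released as a Cr(CO)3 complex, and oxidative decomplexation threatens the hydroquinone monoether. A9 itself needs about five steps (ring C construction, halogenation at C3, alkynylation, desilylation).
- Comparison: structurally it spends its key step on ring B, which the chosen plan buys complete in 6. Mechanistically it is sound but substrate-sensitive. In step count it is longer (about nine to ten steps) and less safe to run.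

Key step: step 5

Remark: 13 is made and used as the racemate, because its single stereocentre (C3) becomes sp2 in step 7. The substitution patterns of 4, 9 and 12 were re-derived atom by atom from 15 and are consistent, so no structure needed correction. The one design change is that the palladium step is run on the silyl ether 5 and not on the free phenol 4.

## Steps

Step 1
Reactants: 1 4-(benzyloxy)-3-methoxybenzaldehyde (benzylvanillin)
Product: 3 4-(benzyloxy)-3-methoxyphenol, via aryl formate 2 (not isolated)
Conditions: mCPBA, CH2Cl2, 0 °C to rt; then K2CO3 (cat.), MeOH, rt
Reagents that add atoms: 3-chloroperoxybenzoic acid (mCPBA), O=C(OO)c1cccc(Cl)c1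
Why: Dakin oxidation in its peracid form: Baeyer–Villiger oxidation of the electron-rich aldehyde should proceed with migration of the para-alkoxyaryl group to give formate 2, which methanolysis cleaves to the phenol; the benzyl and methyl ethers are inert to both stages.

Step 2
Reactants: 3 4-(benzyloxy)-3-methoxyphenol
Product: 5 {[4-(benzyloxy)-2-iodo-5-methoxyphenyl]oxy}tri(propan-2-yl)silane, via iodophenol 4 (not isolated)
Conditions: NIS (1.0 equiv), DMF, 0 °C, dark; then imidazole, iPr3SiCl, rt
Reagents that add atoms: N-iodosuccinimide, O=C1CCC(=O)N1I; chlorotri(propan-2-yl)silane, CC(C)[Si](Cl)(C(C)C)C(C)C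
Why: Electrophilic aromatic iodination should go to the one position that is ortho to the hydroxyl, para to the methoxyl and not flanked by two substituents, as with other 3,4-dialkoxyphenols. Imidazole-mediated silylation in the same flask then masks the phenol, so that no phenoxide is present in the palladium step.

Step 3
Reactants: 6 1-(2,4,5-trimethoxyphenyl)ethan-1-one (2',4',5'-trimethoxyacetophenone)
Product: 7 1-(2,4,5-trimethoxyphenyl)ethenyl trifluoromethanesulfonate
Conditions: KN(SiMe3)2, THF, −78 °C; PhNTf2, −78 to 0 °C; filtration through Et3N-deactivated silica, used at once
Reagents that add atoms: N-phenylbis(trifluoromethanesulfonimide), O=S(=O)(N(c1ccccc1)S(=O)(=O)C(F)(F)F)C(F)(F)F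
Why: Enol triflate formation: the methyl ketone has a single enolisable position and its potassium enolate is O-sulfonylated by the triflimide. Base-only conditions avoid the acid that would ionise this electron-rich α-arylvinyl triflate.

Step 4
Reactants: 7 1-(2,4,5-trimethoxyphenyl)ethenyl trifluoromethanesulfonate; 8 bis(pinacolato)diboron
Product: 9 4,4,5,5-tetramethyl-2-[1-(2,4,5-trimethoxyphenyl)ethenyl]-1,3,2-dioxaborolane
Conditions: PdCl2(PPh3)2 (3 mol %), PPh3 (6 mol %), KOPh, toluene, 50 °C
Reagents that add atoms: none
Why: Miyaura borylation of an alkenyl triflate: oxidative addition to zerovalent palladium, phenoxide-assisted transmetalation with the diboron and reductive elimination. KOPh at 50 °C activates the B–B bond but is too weak to drive Suzuki coupling of 9 with remaining 7.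

Step 5
Reactants: 5 {[4-(benzyloxy)-2-iodo-5-methoxyphenyl]oxy}tri(propan-2-yl)silane; 9 4,4,5,5-tetramethyl-2-[1-(2,4,5-trimethoxyphenyl)ethenyl]-1,3,2-dioxaborolane; 10 carbon monoxide
Product: 11 1-{5-(benzyloxy)-4-methoxy-2-{[tri(propan-2-yl)silyl]oxy}phenyl}-2-(2,4,5-trimethoxyphenyl)prop-2-en-1-one
Conditions: Pd(OAc)2 (5 mol %), PPh3 (20 mol %), K2CO3 (3 equiv), anisole–H2O (20:1), CO (3 bar), BHT (cat.), 80 °C; 9 (1.5 equiv) added in portions
Reagents that add atoms: none
Why: Carbonylative Suzuki–Miyaura coupling: the phosphine reduces Pd(OAc)2 to zerovalent palladium, which inserts into the C–I bond of 5; CO then inserts to give the aroyl complex of divalent palladium, carbonate or hydroxide replaces iodide, the 1-arylvinyl group of 9 is transferred from boron, and reductive elimination forms C4–C3 after C4a–C4. The closest known reaction type is the three-component coupling of aryl iodides, CO and alkenylboron reagents to aryl vinyl ketones. No ring is closed and no stereocentre is created here; ring C is closed only in step 6. The step needs chemoselectivity for the ketone over direct coupling without CO, over capture of the aroyl complex by oxygen nucleophiles and over protodeboronation of 9. CO insertion should win over direct coupling because the aryl group is electron-rich and ortho-substituted and migrates readily to CO, while the 1,1-disubstituted boronate transmetalates slowly and 3 bar of CO keeps the palladium saturated. The silyl ether on O1 secures the second point: with the free phenol 4 that same slow transmetalation would give a phenoxide time to intercept the aroyl complex as an aryl ester or to add to the product enone, so the phenol is carried masked and 4 never meets the catalyst. Portionwise addition of an excess of 9 compensates for protodeboronation, BHT suppresses radical polymerisation of the 1,1-disubstituted enone, and the benzyl and methyl ethers are spectators. Any silyl ether lost to the aqueous carbonate would cyclise to 13 and so rejoin the route in step 6.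

Step 6
Reactants: 11 1-{5-(benzyloxy)-4-methoxy-2-{[tri(propan-2-yl)silyl]oxy}phenyl}-2-(2,4,5-trimethoxyphenyl)prop-2-en-1-one
Product: 13 rac-6-(benzyloxy)-7-methoxy-3-(2,4,5-trimethoxyphenyl)-2,3-dihydro-4H-chromen-4-one, via hydroxy enone 12 (not isolated)
Conditions: Bu4NF (1.1 equiv), THF, 0 °C to rt; aq. NH4Cl
Reagents that add atoms: none
Why: Fluoride cleaves the aryl silyl ether and the liberated phenoxide adds to the unhindered terminal CH2 of the enone (6-endo-trig oxa-Michael addition, forming O1–C2), as 2'-hydroxy-α-methylene deoxybenzoins are known to do under mild base. Protonation of the enolate creates C3 without control, so 13 is racemic, which is immaterial because C3 becomes sp2 in step 7.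

Step 7
Reactants: 13 rac-6-(benzyloxy)-7-methoxy-3-(2,4,5-trimethoxyphenyl)-2,3-dihydro-4H-chromen-4-one
Product: 14 6-(benzyloxy)-7-methoxy-3-(2,4,5-trimethoxyphenyl)-4H-chromen-4-one
Conditions: DDQ (1.5 equiv), 1,4-dioxane (dry), 100 °C
Reagents that add atoms: none
Why: DDQ dehydrogenation of an isoflavanone to the isoflavone: hydride abstraction assisted by the O1 lone pair and by the electron-rich C3 aryl group, then loss of a proton, gives the conjugated chromone. The benzyl ether and the aryl methyl ethers should not be oxidised at a competitive rate under anhydrous conditions.

Step 8
Reactants: 14 6-(benzyloxy)-7-methoxy-3-(2,4,5-trimethoxyphenyl)-4H-chromen-4-one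
Product: 15 6-hydroxy-7-methoxy-3-(2,4,5-trimethoxyphenyl)-4H-chromen-4-one (target)
Conditions: H2 (1 atm), 10% Pd/C, EtOAc–THF, rt, stopped after uptake of one equivalent
Reagents that add atoms: none
Why: Hydrogenolysis of the benzylic C–O bond on palladium should be much faster than hydrogenation of the trisubstituted, vinylogous-ester C2=C3 bond. The aryl methyl ethers are inert.

## Compound list

1 | 4-(benzyloxy)-3-methoxybenzaldehyde (benzylvanillin) | O=Cc1ccc(OCc2ccccc2)c(OC)c1 | starting material
2 | 4-(benzyloxy)-3-methoxyphenyl formate | O=COc1ccc(OCc2ccccc2)c(OC)c1 | intermediate (not isolated)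
3 | 4-(benzyloxy)-3-methoxyphenol | COc1cc(O)ccc1OCc1ccccc1 | intermediate
4 | 4-(benzyloxy)-2-iodo-5-methoxyphenol | COc1cc(O)c(I)cc1OCc1ccccc1 | intermediate (not isolated)
5 | {[4-(benzyloxy)-2-iodo-5-methoxyphenyl]oxy}tri(propan-2-yl)silane | COc1cc(O[Si](C(C)C)(C(C)C)C(C)C)c(I)cc1OCc1ccccc1 | intermediate
6 | 1-(2,4,5-trimethoxyphenyl)ethan-1-one | CC(=O)c1cc(OC)c(OC)cc1OC | starting material
7 | 1-(2,4,5-trimethoxyphenyl)ethenyl trifluoromethanesulfonate | C=C(OS(=O)(=O)C(F)(F)F)c1cc(OC)c(OC)cc1OC | intermediate
8 | bis(pinacolato)diboron | CC1(C)OB(OC1(C)C)B1OC(C)(C)C(C)(C)O1 | starting material
9 | 4,4,5,5-tetramethyl-2-[1-(2,4,5-trimethoxyphenyl)ethenyl]-1,3,2-dioxaborolane | C=C(B1OC(C)(C)C(C)(C)O1)c1cc(OC)c(OC)cc1OC | intermediate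
10 | carbon monoxide | [C-]#[O+] | starting material
11 | 1-{5-(benzyloxy)-4-methoxy-2-{[tri(propan-2-yl)silyl]oxy}phenyl}-2-(2,4,5-trimethoxyphenyl)prop-2-en-1-one | C=C(C(=O)c1cc(OCc2ccccc2)c(OC)cc1O[Si](C(C)C)(C(C)C)C(C)C)c1cc(OC)c(OC)cc1OC | intermediate
12 | 1-[5-(benzyloxy)-2-hydroxy-4-methoxyphenyl]-2-(2,4,5-trimethoxyphenyl)prop-2-en-1-one | C=C(C(=O)c1cc(OCc2ccccc2)c(OC)cc1O)c1cc(OC)c(OC)cc1OC | intermediate (not isolated)
13 | rac-6-(benzyloxy)-7-methoxy-3-(2,4,5-trimethoxyphenyl)-2,3-dihydro-4H-chromen-4-one (racemate, C3 unspecified) | COc1cc2OCC(c3cc(OC)c(OC)cc3OC)C(=O)c2cc1OCc1ccccc1 | intermediate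
14 | 6-(benzyloxy)-7-methoxy-3-(2,4,5-trimethoxyphenyl)-4H-chromen-4-one | COc1cc2occ(-c3cc(OC)c(OC)cc3OC)c(=O)c2cc1OCc1ccccc1 | intermediate
15 | 6-hydroxy-7-methoxy-3-(2,4,5-trimethoxyphenyl)-4H-chromen-4-one | COc1cc2occ(-c3cc(OC)c(OC)cc3OC)c(=O)c2cc1O | target

## Step count and least certain steps

Total step count: 8. Longest linear sequence: 6 steps (1, 2, 5, 6, 7, 8; the boronate branch 3, 4, 5, 6, 7, 8 is equally long).

Step 5 (key step). The most likely failure is slow transfer of the hindered, electron-rich 1-arylvinyl group from boron to the aroyl complex. The complex would then be diverted to the benzoic acid by aqueous carbonate, 9 would be lost to protodeboronation, or, if the palladium is starved of CO, direct coupling without CO would occur. The fallback avoids the three-component coupling and the later dehydrogenation; it sets out from 5 and returns to the route at 14. Commercial 2,4,5-trimethoxyphenylacetic acid is converted (carbonyldiimidazole, MeNHOMe·HCl) into the Weinreb amide N-methoxy-N-methyl-2-(2,4,5-trimethoxyphenyl)acetamide F1. Iodine–magnesium exchange on 5 (iPrMgCl·LiCl, THF, −20 °C) and acylation with F1 should give the silyl-protected deoxybenzoin 1-{5-(benzyloxy)-4-methoxy-2-{[tri(propan-2-yl)silyl]oxy}phenyl}-2-(2,4,5-trimethoxyphenyl)ethan-1-one F2. Bu4NF in THF should release the 2-hydroxydeoxybenzoin 1-[5-(benzyloxy)-2-hydroxy-4-methoxyphenyl]-2-(2,4,5-trimethoxyphenyl)ethan-1-one F3. Heating F3 with N,N-dimethylformamide dimethyl acetal (toluene, 90 °C) should insert C2 at the formyl oxidation level and close ring C to 14, the classical deoxybenzoin route to isoflavones.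

Step 3 (and with it the handling of 7 in step 4). The most likely failure is loss of the triflate by ionisation and hydrolysis back to 6, or by base-induced elimination to the arylacetylene, because the 2,4,5-trimethoxyphenyl group strongly stabilises an α-aryl vinyl cation; losses can also occur on silica and during the 50 °C borylation. The fallback avoids any vinyl electrophile; it sets out from 6 and returns at 9. Condensation of 6 with 2,4,6-tri(propan-2-yl)benzenesulfonohydrazide (MeOH, cat. HCl) should give the hydrazone N'-[(1E)-1-(2,4,5-trimethoxyphenyl)ethylidene]-2,4,6-tri(propan-2-yl)benzenesulfonohydrazide F4. A Shapiro reaction (nBuLi, exactly 2 equiv, THF, −78 to 0 °C) followed by trapping of the vinyl anion with 2-isopropoxy-4,4,5,5-tetramethyl-1,3,2-dioxaborolane should give 9 directly.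

Step 7. The most likely failure is electron-transfer oxidation of ring B, or slow oxidative attack on the benzyl ether, in competition with hydride abstraction at C2; charge-transfer complexation of the quinone by the two electron-rich arenes could also stall the reaction. The fallback replaces the quinone by an enolate-specific dehydrogenation; it sets out from 13 and returns at 14. Soft enolisation (Me3SiOTf, Et3N, CH2Cl2, 0 °C) should give the silyl enol ether {[6-(benzyloxy)-7-methoxy-3-(2,4,5-trimethoxyphenyl)-2H-chromen-4-yl]oxy}trimethylsilane F5. Saegusa–Ito oxidation of F5 with Pd(OAc)2 (MeCN–DMSO, rt to 40 °C) should then give 14 through a palladium enolate at C3 and β-hydride elimination from C2.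

Step 8. The most likely failure is over-reduction, that is hydrogenation of C2=C3 once the benzyl group has gone, or sluggish hydrogenolysis if the catalyst is poisoned by traces carried over from steps 2 and 7. The fallback is a non-reductive Lewis-acid debenzylation, in which alkene reduction cannot occur; it sets out from 14 and ends at 15. BCl3 with pentamethylbenzene as cation scavenger (CH2Cl2, −78 °C) should cleave the benzyl ether selectively. None of the methyl ethers is peri or ortho to the carbonyl, so none is activated towards BCl3. This fallback makes no new compound.

## Further compounds

F1 | step 5 | N-methoxy-N-methyl-2-(2,4,5-trimethoxyphenyl)acetamide | CON(C)C(=O)Cc1cc(OC)c(OC)cc1OC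
F2 | step 5 | 1-{5-(benzyloxy)-4-methoxy-2-{[tri(propan-2-yl)silyl]oxy}phenyl}-2-(2,4,5-trimethoxyphenyl)ethan-1-one | COc1cc(O[Si](C(C)C)(C(C)C)C(C)C)c(cc1OCc1ccccc1)C(=O)Cc1cc(OC)c(OC)cc1OC
F3 | step 5 | 1-[5-(benzyloxy)-2-hydroxy-4-methoxyphenyl]-2-(2,4,5-trimethoxyphenyl)ethan-1-one | COc1cc(O)c(cc1OCc1ccccc1)C(=O)Cc1cc(OC)c(OC)cc1OC
F4 | step 3 | N'-[(1E)-1-(2,4,5-trimethoxyphenyl)ethylidene]-2,4,6-tri(propan-2-yl)benzenesulfonohydrazide | C/C(=N\NS(=O)(=O)c1c(C(C)C)cc(C(C)C)cc1C(C)C)c1cc(OC)c(OC)cc1OC
F5 | step 7 | {[6-(benzyloxy)-7-methoxy-3-(2,4,5-trimethoxyphenyl)-2H-chromen-4-yl]oxy}trimethylsilane | COc1cc2OCC(c3cc(OC)c(OC)cc3OC)=C(O[Si](C)(C)C)c2cc1OCc1ccccc1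
F0 | step 8 | none | none
A1 | alternative 1 | tert-butyl[(4-methoxyfuran-2-yl)oxy]dimethylsilane | COc1coc(O[Si](C)(C)C(C)(C)C)c1
A2 | alternative 1 | 1-(2,4,5-trimethoxyphenyl)but-3-yn-2-one | C#CC(=O)Cc1cc(OC)c(OC)cc1OC
A3 | alternative 1 | 1-{2-[(tert-butyldimethylsilyl)oxy]-5-hydroxy-4-methoxyphenyl}-2-(2,4,5-trimethoxyphenyl)ethan-1-one | COc1cc(O[Si](C)(C)C(C)(C)C)c(cc1O)C(=O)Cc1cc(OC)c(OC)cc1OC
A4 | alternative 2 | 4,5-bis(benzyloxy)-2-(trimethylsilyl)phenyl trifluoromethanesulfonate | C[Si](C)(C)c1cc(OCc2ccccc2)c(OCc2ccccc2)cc1OS(=O)(=O)C(F)(F)F
A5 | alternative 2 | (2E)-3-methoxy-2-(2,4,5-trimethoxyphenyl)prop-2-enoic acid | CO/C=C(/C(=O)O)c1cc(OC)c(OC)cc1OC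
A6 | alternative 2 | 6,7-bis(benzyloxy)-3-(2,4,5-trimethoxyphenyl)-4H-chromen-4-one | COc1cc(OC)c(cc1OC)-c1coc2cc(OCc3ccccc3)c(OCc3ccccc3)cc2c1=O
A7 | alternative 2 | 6,7-dihydroxy-3-(2,4,5-trimethoxyphenyl)-4H-chromen-4-one | COc1cc(OC)c(cc1OC)-c1coc2cc(O)c(O)cc2c1=O
A8 | alternative 3 | pentacarbonyl[methoxy(1-methoxyethenyl)carbene]chromium, (CO)5Cr=C(OMe)C(OMe)=CH2 | C=C(OC)C(OC)=[Cr](=C=O)(=C=O)(=C=O)(=C=O)=C=O
A9 | alternative 3 | 6-(benzyloxy)-3-ethynyl-7-methoxy-4H-chromen-4-one | C#Cc1coc2cc(OC)c(OCc3ccccc3)cc2c1=O
A10 | alternative 3 | 6-(benzyloxy)-3-(2-hydroxy-4,5-dimethoxyphenyl)-7-methoxy-4H-chromen-4-one | COc1cc2occ(-c3cc(OC)c(OC)cc3O)c(=O)c2cc1OCc1ccccc1
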